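**Retrosynthetic overview**

1. Numbering (eremophilane): ring A = C1–C5 and C10, ring B = C5–C10. C2 bears the acetate, C4 and C5 the methyls (the C5 methyl defines the β face), C7 the isopropenyl group (C11), C8 the free hydroxyl, C9 the angelate, C10 the α-hydrogen (trans-decalin).
2. Late disconnections: O9 angelate and O2 acetate (acylations), isopropenyl from a tertiary C11 chloride, C10–H by hydroxyl-directed hydrogenation of a Δ1(10)-2-ketone, 8α,9α-diol by dihydroxylation of a 1(10),8-dien-2-one.
3. Central disconnection: ring A is closed at C1–C10 by aldol condensation of a C2 methyl ketone onto a C10 ketone, in the same operation that cleaves an extra C9–C11 bond. The precursor is a pinane 1,5-diketone.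
4. Enabling feature: C11 (on C7) and C9 are both one bond from the C7–C8 edge of ring B, so C7, C8, C9 and C11 can be the cyclobutane of (+)-nopinone, whose carbonyl is C10. This ring fixes C7, steers the side chain at C5 anti to C11 (C5 methyl cis to the C7 substituent), and is opened by acid next to the C10 ketone.
5. Ring order: ring B arrives as the nopinone bicycle, the C4–C5 bond is made by a Mukaiyama–Michael addition, and ring A is closed in the key step while the four-membered ring is opened.

Key step: step 3

Remark: α/β descriptors refer to the numbering above; all decalin intermediates carry 4β,5β-dimethyl groups and a 7β side chain (7αH). (+)-Nopinone, (E)-pent-3-en-2-one and angelic acid are taken as purchased.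

**Route**

Step 1
Reactants: 1 (1R,5S)-(+)-nopinone
Product: 2 trans-3-methylnopinone [(1R,3S,5S)-3,6,6-trimethylbicyclo[3.1.1]heptan-2-one; methyl anti to the gem-dimethyl bridge]
Conditions: LiN(i-Pr)2, THF, −78 °C; MeI, −78 → 0 °C
Reagents that add atoms: iodomethane, CI
Why: Kinetic enolate alkylation, in which only C3 of nopinone (the future C5) can enolise because the other α-carbon is a bridgehead and iodomethane enters anti to the gem-dimethyl bridge; this centre is made planar again in step 2, so its configuration is not carried forward.

Step 2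
Reactants: 2 trans-3-methylnopinone; 3 (E)-pent-3-en-2-one
Product: 5 pinane 1,5-diketone (1R,3R,5R)-3,6,6-trimethyl-3-[(2S)-4-oxopentan-2-yl]bicyclo[3.1.1]heptan-2-one, via silyl enol ether 4 (not isolated)
Conditions: LiN(i-Pr)2, THF, 0 °C; Me3SiCl; pentane, filtration; then 3, TiCl4, CH2Cl2, −78 °C; H2O
Reagents that add atoms: chlorotrimethylsilane, C[Si](C)(C)Cl (silyl group in intermediate 4 only)
Why: Mukaiyama–Michael addition in which the TiCl4-activated enone is attacked by the tetrasubstituted silyl enol ether on the face away from the gem-dimethyl bridge, so the chain ends anti and the C5 methyl syn to that bridge (the later C5/C7 cis relationship), while C4 should arise from an open staggered transition state whose enone β-methyl avoids the sector crowded by the ring methyl and the cis-disposed siloxy group, the sense that leads to cis-vicinal dimethyl octalones from 2-methylcyclohexanone silyl enol ethers.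

Step 3
Reactants: 5 pinane 1,5-diketone
Product: 8 chloro enone (4S,4aR,6R)-6-(2-chloropropan-2-yl)-4,4a-dimethyl-4,4a,5,6,7,8-hexahydronaphthalen-2(3H)-one, via ring-opened chloro diketone 6 (not isolated), via fused ketol 7 (not isolated)
Conditions: HCl (g), AcOH, rt
Reagents that add atoms: hydrogen chloride, Cl
Why: Protonation of the ring ketone of 5 triggers heterolysis of the strained C9–C11 cyclobutane bond to an enol and a tertiary cation, chloride traps the cation and the enol ketonises to 6; the methyl ketone then enolises towards C1, attacks the C10 carbonyl, and ketol 7 loses water to the conjugated enone 8. The closest known reaction types are the hydrogen chloride opening of nopinone-type cyclobutyl ketones to 4-(2-chloropropan-2-yl)cyclohexanones and the acid-mediated aldol stage of a Robinson annulation, a combination known for closely related pinane 1,5-diketones. Ring A closes by a 6-(enolendo)-exo-trig aldol addition followed by dehydration, while the four-membered ring opens. No stereocentre is created (C10 becomes trigonal), but three are delivered intact: C7 is the untouched nopinone bridgehead, and C4 and C5 come from step 2. The step needs cleavage of C9–C11 and not C8–C9, secured because only the former gives a tertiary cation, and it needs the fused and not the bridged aldol (C9 enol onto the C2 carbonyl), secured because the bridged ketol cannot dehydrate and reverts, so only the fused pathway is drained by elimination. Chloride capture at C11 also masks the isopropenyl group for steps 4 to 8.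

Step 4
Reactants: 8 chloro enone
Product: 9 chloro dienone 11-chloro-7αH-eremophila-1(10),8-dien-2-one
Conditions: chloranil, t-BuOH, reflux
Reagents that add atoms: none
Why: Quinone dehydrogenation through the extended dienol (C2 enol conjugated to C9=C10) with hydride loss from C8, which should give the linear dienone as in the conversion of Δ4-3-keto steroids into 4,6-dien-3-ones, the weakly ionising medium sparing the tertiary chloride.

Step 5
Reactants: 9 chloro dienone
Product: 10 diol enone 11-chloro-8α,9α-dihydroxy-7αH-eremophil-1(10)-en-2-one
Conditions: OsO4 (cat.), N-methylmorpholine N-oxide, acetone–H2O (10:1), rt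
Reagents that add atoms: N-methylmorpholine N-oxide, C[N+]1([O-])CCOCC1; water, O
Why: Upjohn dihydroxylation of the more electron-rich γ,δ-alkene, syn and from the α face, because the exocyclic C1=C10 bond holds the C5 methyl axial over ring B and the 7β-chloroalkyl group flanks C8 on the same face; the low water content protects the tertiary chloride.

Step 6
Reactants: 10 diol enone
Product: 11 keto diol 11-chloro-8α,9α-dihydroxy-7αH,10αH-eremophilan-2-one (trans-fused)
Conditions: H2 (1 atm), [Ir(cod)(PCy3)(py)]PF6 (10 mol %), CH2Cl2, rt
Reagents that add atoms: none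
Why: Hydroxyl-directed homogeneous hydrogenation in which the allylic 9α-hydroxyl and the homoallylic 8α-hydroxyl bind the cationic iridium complex and deliver hydrogen to the α face of C1=C10, setting the 10α-hydrogen; the chloride mask means no other alkene competes.

Step 7
Reactants: 11 keto diol
Product: 12 acetonide ketone (8α,9α-O-isopropylidene acetal of 11)
Conditions: 2-methoxypropene, PPTS (cat.), CH2Cl2, 0 °C → rt
Reagents that add atoms: 2-methoxypropene, COC(C)=C
Why: Kinetic acetonide formation on the cis-diol, which ties up the C8 hydroxyl that as a γ-chloro alkoxide could undergo Grob-type fragmentation in step 9 and leaves O2 as the only oxygen to be acetylated in step 10.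

Step 8
Reactants: 12 acetonide ketone
Product: 13 chloro alcohol 11-chloro-8α,9α-(isopropylidenedioxy)-7αH,10αH-eremophilan-2α-ol
Conditions: LiBH(s-Bu)3, THF, −78 °C; H2O
Reagents that add atoms: none
Why: Bulky-hydride reduction of the C2 ketone of the chair ring A from the equatorial direction, which should give the axial 2α-alcohol as with 5α-3-keto steroids and their 3α-alcohols.

Step 9
Reactants: 13 chloro alcohol
Product: 14 isopropenyl alcohol 8α,9α-(isopropylidenedioxy)-7αH,10αH-eremophil-11-en-2α-ol
Conditions: KOt-Bu, DMSO, rt
Reagents that add atoms: none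
Why: E2 dehydrochlorination in which the bulky base should take one of the six methyl hydrogens and not the hindered ring methine at C7 (Hofmann orientation), giving the isopropenyl group without touching C7.

Step 10
Reactants: 14 isopropenyl alcohol
Product: 15 acetate (2α-acetate of 14)
Conditions: Ac2O, Et3N, DMAP (cat.), CH2Cl2, rt
Reagents that add atoms: acetic anhydride, CC(=O)OC(C)=O
Why: DMAP-catalysed acylation of the only free hydroxyl, with retention at C2.

Step 11
Reactants: 15 acetate
Product: 16 diol acetate 2α-acetoxy-7αH,10αH-eremophil-11-ene-8α,9α-diol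
Conditions: AcOH–H2O (4:1), 45 °C
Reagents that add atoms: none
Why: Mild acid hydrolysis of the isopropylidene acetal, conditions that the acetate and the isopropenyl group should tolerate.

Step 12
Reactants: 16 diol acetate; 17 angelic acid [(Z)-2-methylbut-2-enoic acid]
Product: 20 target 2α-acetoxy-9α-angeloyloxy-7αH,10αH-eremophil-11-en-8α-ol, via stannylene acetal 18 (not isolated), via mixed anhydride 19 (not isolated)
Conditions: 16, Bu2SnO, toluene, reflux (Dean–Stark); separately 17, 2,4,6-trichlorobenzoyl chloride, Et3N, toluene, rt; combine, rt → 60 °C; aqueous work-up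
Reagents that add atoms: dibutyltin oxide, CCCC[Sn](=O)CCCC (tin unit in intermediate 18 only); 2,4,6-trichlorobenzoyl chloride, O=C(Cl)c1c(Cl)cc(Cl)cc1Cl (aroyl unit in intermediate 19 only)
Why: Stannylene-acetal-directed monoacylation, which activates the equatorial, less encumbered O9 of the cis-diol (O8 is flanked by the C7 isopropenyl group), combined with a Yamaguchi mixed anhydride that transfers the angeloyl group at its unhindered carbonyl without a nucleophilic catalyst that would isomerise Z to E.

**Compound list**

1 | (1R,5S)-(+)-nopinone (6,6-dimethylbicyclo[3.1.1]heptan-2-one) | CC1(C)[C@H]2CCC(=O)[C@@H]1C2 | starting material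
2 | trans-3-methylnopinone, (1R,3S,5S)-3,6,6-trimethylbicyclo[3.1.1]heptan-2-one | CC1(C)[C@H]2C[C@H](C)C(=O)[C@@H]1C2 | intermediate
3 | (E)-pent-3-en-2-one | C/C=C/C(C)=O | starting material
4 | trimethylsilyl enol ether of 2 (3,6,6-trimethyl-2-trimethylsilyloxybicyclo[3.1.1]hept-2-ene, bridgeheads as in 1) | CC1(C)[C@H]2CC(C)=C(O[Si](C)(C)C)[C@@H]1C2 | intermediate
5 | (1R,3R,5R)-3,6,6-trimethyl-3-[(2S)-4-oxopentan-2-yl]bicyclo[3.1.1]heptan-2-one (3-methyl syn, side chain anti to the gem-dimethyl bridge) | CC1(C)[C@H]2C[C@](C)([C@@H](C)CC(C)=O)C(=O)[C@@H]1C2 | intermediate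
6 | (2R,4R)-4-(2-chloropropan-2-yl)-2-methyl-2-[(2S)-4-oxopentan-2-yl]cyclohexan-1-one | CC(C)(Cl)[C@H]1C[C@](C)([C@@H](C)CC(C)=O)C(=O)CC1 | intermediate
7 | fused ketol, 11-chloro-10β-hydroxy-7αH-eremophilan-2-one (cis-fused isomer expected; C10 configuration without consequence) | CC(C)(Cl)[C@H]1C[C@]2(C)[C@@H](C)CC(=O)C[C@]2(O)CC1 | intermediate
8 | (4S,4aR,6R)-6-(2-chloropropan-2-yl)-4,4a-dimethyl-4,4a,5,6,7,8-hexahydronaphthalen-2(3H)-one (11-chloro-7αH-eremophil-1(10)-en-2-one) | CC(C)(Cl)[C@H]1C[C@]2(C)[C@@H](C)CC(=O)C=C2CC1 | intermediate
9 | 11-chloro-7αH-eremophila-1(10),8-dien-2-one | CC(C)(Cl)[C@H]1C[C@]2(C)[C@@H](C)CC(=O)C=C2C=C1 | intermediate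
10 | 11-chloro-8α,9α-dihydroxy-7αH-eremophil-1(10)-en-2-one | CC(C)(Cl)[C@H]1C[C@]2(C)[C@@H](C)CC(=O)C=C2[C@H](O)[C@@H]1O | intermediate
11 | 11-chloro-8α,9α-dihydroxy-7αH,10αH-eremophilan-2-one | CC(C)(Cl)[C@H]1C[C@]2(C)[C@@H](C)CC(=O)C[C@H]2[C@H](O)[C@@H]1O | intermediate
12 | 8α,9α-O-isopropylidene acetal of 11 | CC(C)(Cl)[C@H]1C[C@]2(C)[C@@H](C)CC(=O)C[C@H]2[C@H](OC3(C)C)[C@@H]1O3 | intermediate
13 | 11-chloro-8α,9α-(isopropylidenedioxy)-7αH,10αH-eremophilan-2α-ol | CC(C)(Cl)[C@H]1C[C@]2(C)[C@@H](C)C[C@H](O)C[C@H]2[C@H](OC3(C)C)[C@@H]1O3 | intermediate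
14 | 8α,9α-(isopropylidenedioxy)-7αH,10αH-eremophil-11-en-2α-ol | C=C(C)[C@H]1C[C@]2(C)[C@@H](C)C[C@H](O)C[C@H]2[C@H](OC3(C)C)[C@@H]1O3 | intermediate
15 | 2α-acetoxy-8α,9α-(isopropylidenedioxy)-7αH,10αH-eremophil-11-ene | C=C(C)[C@H]1C[C@]2(C)[C@@H](C)C[C@H](OC(C)=O)C[C@H]2[C@H](OC3(C)C)[C@@H]1O3 | intermediate
16 | 2α-acetoxy-7αH,10αH-eremophil-11-ene-8α,9α-diol | C=C(C)[C@H]1C[C@]2(C)[C@@H](C)C[C@H](OC(C)=O)C[C@H]2[C@H](O)[C@@H]1O | intermediate
17 | angelic acid, (Z)-2-methylbut-2-enoic acid | C/C=C(/C)C(=O)O | starting material
18 | 8,9-O-dibutylstannylene acetal of 16 | C=C(C)[C@H]1C[C@]2(C)[C@@H](C)C[C@H](OC(C)=O)C[C@H]2[C@H](O[Sn]3(CCCC)CCCC)[C@@H]1O3 | intermediate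
19 | angelic 2,4,6-trichlorobenzoic anhydride | C/C=C(/C)C(=O)OC(=O)c1c(Cl)cc(Cl)cc1Cl | intermediate
20 | 2α-acetoxy-9α-angeloyloxy-7αH,10αH-eremophil-11-en-8α-ol, (2S,4S,5R,7R,8R,9S,10R), CNP0217919.1 | C=C(C)[C@H]1C[C@]2(C)[C@@H](C)C[C@H](OC(C)=O)C[C@H]2[C@H](OC(=O)/C(C)=C\C)[C@@H]1O | target

**Step count and risks**

Total step count: 12. Longest linear sequence: 12 steps (1 → 20).

Steps most likely to fail:

1. Step 2. What may go wrong is poor facial discrimination at the enone β-carbon, which would erode the C4 configuration, together with slow bond formation at the hindered tetrasubstituted enol ether. Fallback: set out from 2 and 3 and run a base-mediated Robinson annulation (NaH, dioxane, rt; then NaOMe, MeOH, reflux). The Michael addition then passes through a sodium-chelated closed transition state, the variant associated with cis-vicinal dimethyl octalones, and the aldol condensation takes place on the intact bicycle to give the tricyclic enone F1. Treating the tricyclic enone F1 with HCl (g) in AcOH opens the cyclobutane by vinylogous cleavage of the protonated enone with chloride capture, and the route is rejoined at 8.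

2. Step 6. What may go wrong is slow turnover or deactivation of the iridium catalyst on a conjugated, β,β-disubstituted enone, with competing isomerisation of the allylic alcohol to a ketone. Fallback: set out from 10 and reduce the enone by metal-hydride hydrogen-atom transfer (Mn(dpm)3, dpm = 2,2,6,6-tetramethylheptane-3,5-dionate, PhSiH3, i-PrOH, rt). Hydrogen is then delivered to the ring-fusion carbon from the open α face, away from the C5 methyl and the C7 chloroalkyl group, and the route is rejoined directly at 11 with no new compound.

3. Step 12. What may go wrong is Z to E isomerisation of the angeloyl unit during activation and transfer, or acyl transfer from the hindered mixed anhydride slow enough that acylation at O8 or acyl migration competes. Fallback: set out from 16 through stannylene acetal 18 and acylate it at 0 °C with the small, non-isomerisable 2-[bis(2,2,2-trifluoroethoxy)phosphoryl]propanoyl chloride to give the 9-O-phosphonopropanoate F2. The 9-O-phosphonopropanoate F2 is then subjected to a Still–Gennari olefination (KN(SiMe3)2, 18-crown-6, THF, −78 °C; acetaldehyde), which builds the (Z)-2-methylbut-2-enoate on the substrate and rejoins the route at 20.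

Further compounds
F1 | step 2 | tricyclic enone, Robinson annulation product of 2 and 3 with the cyclobutane intact (C9–C11 bond still present, Δ1(10)-2-one) | CC1(C)[C@H]2C[C@]3(C)[C@@H](C)CC(=O)C=C3[C@@H]1C2
F0 | step 6 | none | none
F2 | step 12 | 9-O-{2-[bis(2,2,2-trifluoroethoxy)phosphoryl]propanoyl} derivative of 16 (epimeric at the phosphonate α-carbon) | C=C(C)[C@H]1C[C@]2(C)[C@@H](C)C[C@H](OC(C)=O)C[C@H]2[C@H](OC(=O)C(C)P(=O)(OCC(F)(F)F)OCC(F)(F)F)[C@@H]1O
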